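## Retrosynthetic overview

1. The target is methyl (13R)-17-acetoxy-3β-hydroxylabd-7-en-15-oate. The 3β-alcohol is traced to the C3 ketone, the 7-en-17-yl acetate to an 8(17)-alkene (allylic oxidation at C7, then 1,3-transposition), and the 4,4-dimethyl/5α-H array to reductive methylation of a 4-methyl-4-en-3-one.
2. The strategy rests on ring A: C3 bears the oxygen, its neighbour C4 bears a methyl group, and C10, opposite C3 in the ring, is a methylated quaternary carbon. Ring A is therefore a dearomatized 2,4-dimethylphenol whose para position is C10 and whose meta position C5 carries C6.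
3. Key disconnection: the C6–C7 and C9–C10 bonds of ring B, made in one palladium-catalysed dearomative [3+3] annulation. Phenol sulfone 8 supplies C6 and C10 as nucleophiles; bis-carbonate 18 supplies C7–C8(=C17)–C9 as the electrophile, with the C11–C16 side chain attached.
4. Fragment 1 (8) comes from 2,6-dimethylbenzoic acid. Fragment 2 (18) comes from methyl (R)-citronellate (C13) and 2-bromoprop-2-en-1-ol, with C9 set by oxazaborolidine reduction.
5. Ring order: ring A enters as the arene; ring B is the only ring formed (step 14).

Key step: step 14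

Remark on the chemistry: C9 is fixed as (S) in 16–18 so that net retention in step 14 gives the 9α-H configuration; the ligand antipode that furnishes 10R is the one used in step 14, and its match with the substrate would have to be established. The sulfonyl group is removed before the dissolving-metal step because a γ-sulfonyl enone would expel sulfinate there, and C15 is carried through that step as the carboxylate.

## Route

Step 1
Reactants: 1 2,6-dimethylbenzoic acid
Product: 2 2,6-dimethyl-3-nitrobenzoic acid
Conditions: fuming HNO3, conc. H2SO4, 0 °C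
Reagents that add atoms: nitric acid (O[N+](=O)[O-])
Why: electrophilic aromatic nitration; C3 (equivalent to C5) is the only position ortho/para to both methyl groups and meta to the carboxyl group, and the nitro group should stop a second substitution.

Step 2
Reactants: 2 2,6-dimethyl-3-nitrobenzoic acid
Product: 3 3-amino-2,6-dimethylbenzoic acid
Conditions: H2 (1 atm), Pd/C, MeOH, rt
Reagents that add atoms: none
Why: catalytic hydrogenation of an aromatic nitro group, which leaves the hindered acid and the ring untouched.

Step 3
Reactants: 3 3-amino-2,6-dimethylbenzoic acid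
Product: 5 3-hydroxy-2,6-dimethylbenzoic acid, via diazonium hydrogensulfate 4 (not isolated)
Conditions: NaNO2, aq. H2SO4, 0 °C; then added to hot aq. H2SO4 (about 100 °C)
Reagents that add atoms: water (O)
Why: diazotization followed by thermal hydrolysis of the arenediazonium salt, the standard conversion of an aminobenzoic acid into the hydroxybenzoic acid.

Step 4
Reactants: 5 3-hydroxy-2,6-dimethylbenzoic acid
Product: 6 3-(hydroxymethyl)-2,4-dimethylphenol
Conditions: LiAlH4 (excess), THF, reflux; dilute HCl work-up
Reagents that add atoms: none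
Why: hydride reduction of a carboxylate to the benzylic alcohol, which is known to proceed at reflux for 2,6-disubstituted benzoic acids; the phenoxide is inert.

Step 5
Reactants: 6 3-(hydroxymethyl)-2,4-dimethylphenol
Product: 7 3-(bromomethyl)-2,4-dimethylphenol
Conditions: PBr3, Et2O/THF, 0 °C; aqueous work-up, used crude
Reagents that add atoms: phosphorus tribromide (BrP(Br)Br)
Why: bromide displacement on the benzylic phosphite at low temperature avoids the strong acid that could cause Friedel–Crafts self-benzylation; the meta-hydroxy group cannot form a quinone methide and is returned on work-up.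

Step 6
Reactants: 7 3-(bromomethyl)-2,4-dimethylphenol
Product: 8 2,4-dimethyl-3-[(phenylsulfonyl)methyl]phenol (fragment 1)
Conditions: PhSO2Na, DMF, rt to 50 °C
Reagents that add atoms: sodium benzenesulfinate ([Na+].[O-]S(=O)c1ccccc1)
Why: S-alkylation of the sulfinate by a benzylic bromide (SN2) gives the sulfone, and the un-ionized phenol does not compete.

Step 7
Reactants: 9 methyl (R)-citronellate
Product: 11 methyl (3R)-3-methyl-6-oxohexanoate, via ozonide 10 (not isolated)
Conditions: O3, CH2Cl2, −78 °C; then PPh3, −78 °C to rt
Reagents that add atoms: ozone ([O-][O+]=O)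
Why: ozonolysis of the trisubstituted alkene with reductive work-up; the C13 stereocentre is β to the ester and γ to the new aldehyde, so it cannot epimerize.

Step 8
Reactants: 12 2-bromoprop-2-en-1-ol
Product: 13 [(2-bromoprop-2-en-1-yl)oxy](tert-butyl)dimethylsilane
Conditions: TBSCl, imidazole, CH2Cl2, rt
Reagents that add atoms: tert-butyldimethylsilyl chloride (CC(C)(C)[Si](C)(C)Cl)
Why: silylation of the primary allylic alcohol; a silyl ether, unlike an ester or carbonate, is not expelled from the alkenylmetal species of the next step.

Step 9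
Reactants: 11 methyl (3R)-3-methyl-6-oxohexanoate; 13 [(2-bromoprop-2-en-1-yl)oxy](tert-butyl)dimethylsilane
Product: 14 methyl (3R,6RS)-8-[(tert-butyldimethylsilyl)oxy]-6-hydroxy-3-methyl-7-methylideneoctanoate (both C9 epimers, labdane numbering)
Conditions: CrCl2 (4 equiv), NiCl2 (2 mol %), DMF, rt
Reagents that add atoms: none
Why: Nozaki–Hiyama–Kishi coupling of the alkenyl bromide with the aldehyde forms C8–C9 chemoselectively in the presence of the methyl ester; the new carbinol centre is not controlled here and is corrected in steps 10 and 11.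

Step 10
Reactants: 14 methyl (3R,6RS)-8-[(tert-butyldimethylsilyl)oxy]-6-hydroxy-3-methyl-7-methylideneoctanoate
Product: 15 methyl (3R)-8-[(tert-butyldimethylsilyl)oxy]-3-methyl-7-methylidene-6-oxooctanoate
Conditions: Dess–Martin periodinane, CH2Cl2, 0 °C to rt; used at once
Reagents that add atoms: none
Why: Dess–Martin oxidation of the secondary allylic alcohol gives the α-methylene ketone under neutral conditions and removes the uncontrolled stereocentre.

Step 11
Reactants: 15 methyl (3R)-8-[(tert-butyldimethylsilyl)oxy]-3-methyl-7-methylidene-6-oxooctanoate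
Product: 16 methyl (3R,6S)-8-[(tert-butyldimethylsilyl)oxy]-6-hydroxy-3-methyl-7-methylideneoctanoate
Conditions: (R)-2-methyl-CBS-oxazaborolidine (20 mol %), catecholborane, toluene, −78 °C
Reagents that add atoms: none
Why: Corey–Bakshi–Shibata reduction in the 1,2-mode; with the α-substituted vinyl group as the large substituent and the CH2 chain as the small one, the (R)-catalyst should deliver hydride to give the (S)-carbinol at C9.

Step 12
Reactants: 16 methyl (3R,6S)-8-[(tert-butyldimethylsilyl)oxy]-6-hydroxy-3-methyl-7-methylideneoctanoate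
Product: 17 methyl (3R,6S)-6,8-dihydroxy-3-methyl-7-methylideneoctanoate
Conditions: HF·pyridine, THF, 0 °C to rt
Reagents that add atoms: none
Why: fluoride-mediated cleavage of the primary silyl ether under buffered conditions that spare the ester and the allylic carbinol.

Step 13
Reactants: 17 methyl (3R,6S)-6,8-dihydroxy-3-methyl-7-methylideneoctanoate
Product: 18 methyl (3R,6S)-6,8-bis[(methoxycarbonyl)oxy]-3-methyl-7-methylideneoctanoate (fragment 2)
Conditions: ClCO2Me (3 equiv), pyridine, DMAP (cat.), CH2Cl2, 0 °C to rt
Reagents that add atoms: methyl chloroformate (COC(=O)Cl)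
Why: acylation of both hydroxyl groups gives the two allylic methyl carbonates without touching C9, whose configuration stays (S).

Step 14
Reactants: 8 2,4-dimethyl-3-[(phenylsulfonyl)methyl]phenol; 18 methyl (3R,6S)-6,8-bis[(methoxycarbonyl)oxy]-3-methyl-7-methylideneoctanoate
Product: 20 methyl (13R)-3-oxo-6-(phenylsulfonyl)-19-norlabda-1,4,8(17)-trien-15-oate, via mono-allylated sulfone carbonate 19 (not isolated)
Conditions: 8, LiN(SiMe3)2 (2.1 equiv), THF, −78 to 0 °C; then 18 (1.0 equiv), Pd2(dba)3·CHCl3 (2.5 mol %), trans-N,N′-bis[2-(diphenylphosphino)benzoyl]cyclohexane-1,2-diamine (7.5 mol %, whichever enantiomer leads to the 10R series), THF (0.02 M), 0 °C to rt; aq. NH4Cl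
Reagents that add atoms: none
Why: Proposed new method: the primary carbonate of 18 should be the first to be ionized by zerovalent palladium, and the resulting 2-substituted π-allyl unit (C7–C8–C17, both termini CH2 and therefore equivalent) is captured by the soft sulfonyl carbanion C6 of the dianion of 8 to give 19; the secondary carbonate is then ionized with inversion at C9, and the new π-allyl complex of divalent palladium (C17–C8–C9) is closed by the phenoxide para carbon C10 attacking C9 anti to the metal. The closest known reaction types are the palladium-catalysed intramolecular allylic dearomatization of phenols and the double allylic alkylation of bis-nucleophiles by 2-methylenepropane-1,3-diyl dicarbonates, which are merged here into one annulation. Ring B is closed in a six-membered mode by this outer-sphere C-alkylation, C10 bonding to the allyl terminus C9 and leaving C17 as the exocyclic methylene; the alternatives are an eight-membered ring (C10 to C17), a four-membered ring (C6 to C9) or a macrocyclic O-allylation that the catalyst would reopen. C9 should keep the configuration of the (S)-carbonate through double inversion, provided ring closure is faster than π–σ–π exchange through the CH2 terminus C17, and C10 is set by the chiral ligand, which must present the phenoxide face that places the C10 methyl (C20) cis to C11. The step needs C10 to win over the equally placed ortho carbon C4: C10 carries the larger coefficient of the phenoxide HOMO and is flanked by C1–H, whereas C4 lies beside the lithium-aggregated oxygen, and the cross-conjugated dienone is the more stable product should C-allylation be reversible. C6 is formed as both epimers, which is of no consequence because the sulfonyl group is removed in step 15, and the high dilution is meant to suppress intermolecular second allylation.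

Step 15
Reactants: 20 methyl (13R)-3-oxo-6-(phenylsulfonyl)-19-norlabda-1,4,8(17)-trien-15-oate
Product: 21 methyl (13R)-3-oxo-19-norlabda-1,4,8(17)-trien-15-oate
Conditions: Al(Hg), THF/H2O (10:1), 0 °C to rt; then DBU (0.2 equiv), CH2Cl2, rt
Reagents that add atoms: none
Why: reductive desulfonylation of a vinylogous β-keto sulfone: two-electron transfer from Al(Hg) into the dienone expels sulfinate from C6 and water protonates the trienolate, DBU then returning any C4-protonated material to full conjugation, while ester and 8(17)-alkene are inert.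

Step 16
Reactants: 21 methyl (13R)-3-oxo-19-norlabda-1,4,8(17)-trien-15-oate
Product: 22 methyl (13R)-3-oxo-19-norlabda-4,8(17)-dien-15-oate
Conditions: [(Ph3P)CuH]6 (0.5 equiv of hexamer), H2O (3 equiv), benzene, rt
Reagents that add atoms: none
Why: copper hydride conjugate reduction: hydride adds to the less substituted β-carbon C1 and the copper enolate is protonated at C2, while the tetrasubstituted C4=C5 enone and the isolated 8(17)-alkene should not react.

Step 17
Reactants: 22 methyl (13R)-3-oxo-19-norlabda-4,8(17)-dien-15-oate
Product: 23 (13R)-3-oxo-19-norlabda-4,8(17)-dien-15-oic acid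
Conditions: LiOH·H2O, THF/MeOH/H2O, rt; then 1 M HCl to pH 3
Reagents that add atoms: lithium hydroxide ([Li+].[OH-])
Why: ester saponification, so that C15 enters the dissolving-metal step as a carboxylate, which solvated electrons do not reduce; C13 is β to the carboxyl group and cannot epimerize.

Step 18
Reactants: 23 (13R)-3-oxo-19-norlabda-4,8(17)-dien-15-oic acid
Product: 25 (13R)-3-oxolabd-8(17)-en-15-oic acid, via dilithium enolate carboxylate 24 (not isolated)
Conditions: Li (4 equiv), NH3(l)/THF, t-BuOH (1 equiv), −78 °C; isoprene; MeI (excess), −78 to −33 °C; aq. NH4Cl, then 1 M HCl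
Reagents that add atoms: iodomethane (CI)
Why: reductive alkylation of an enone: the β-carbanion at C5 is protonated axially on the α-face to give the trans ring fusion (5α-H), and the regiodefined C3–C4 lithium enolate is methylated at C4 to give the gem-dimethyl group, while the carboxylate and the isolated alkene are untouched.

Step 19
Reactants: 25 (13R)-3-oxolabd-8(17)-en-15-oic acid
Product: 26 methyl (13R)-3-oxolabd-8(17)-en-15-oate
Conditions: Me3SiCHN2, MeOH/toluene, 0 °C to rt
Reagents that add atoms: (trimethylsilyl)diazomethane (C[Si](C)(C)C=[N+]=[N-])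
Why: mild O-methylation of the carboxylic acid by the diazoalkane, which restores the methyl ester whether or not the carboxylate was alkylated in step 18.

Step 20
Reactants: 26 methyl (13R)-3-oxolabd-8(17)-en-15-oate
Product: 27 methyl (13R)-7α-hydroxy-3-oxolabd-8(17)-en-15-oate
Conditions: SeO2 (0.5 equiv), t-BuOOH (3 equiv), CH2Cl2, rt
Reagents that add atoms: selenium dioxide (O=[Se]=O); tert-butyl hydroperoxide (CC(C)(C)OO)
Why: selenium dioxide allylic oxidation (ene reaction, then [2,3]-sigmatropic shift): the ring methylene C7 should react in preference to the hindered methine C9, and oxygen is delivered axially on the α-face to give the 7α-alcohol with the alkene back at C8=C17.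

Step 21
Reactants: 27 methyl (13R)-7α-hydroxy-3-oxolabd-8(17)-en-15-oate
Product: 29 methyl (13R)-17-chloro-3-oxolabd-7-en-15-oate, via allylic chlorosulfite 28 (not isolated)
Conditions: SOCl2 (1.2 equiv), Et2O, 0 °C to rt, no base
Reagents that add atoms: thionyl chloride (ClS(Cl)=O)
Why: the axial allylic chlorosulfite should collapse by the cyclic SNi′ path, delivering chloride to C17 and moving the alkene to the more substituted C7=C8 position, as secondary 2-methylenecycloalkanols are known to do.

Step 22
Reactants: 29 methyl (13R)-17-chloro-3-oxolabd-7-en-15-oate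
Product: 30 methyl (13R)-17-acetoxy-3-oxolabd-7-en-15-oate
Conditions: CsOAc, DMF, rt to 40 °C
Reagents that add atoms: caesium acetate ([Cs+].CC(=O)[O-])
Why: SN2 displacement of a primary allylic chloride by acetate.

Step 23
Reactants: 30 methyl (13R)-17-acetoxy-3-oxolabd-7-en-15-oate
Product: 31 methyl (13R)-17-acetoxy-3β-hydroxylabd-7-en-15-oate (target)
Conditions: NaBH4, MeOH/THF, −20 to 0 °C
Reagents that add atoms: none
Why: borohydride reduction of the 4,4-dimethyl-3-ketone with axial hydride delivery on the α-face, which should give mainly the equatorial 3β-alcohol; the methyl ester and the allylic acetate are not reduced at this temperature.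

## Compound list

1 | 2,6-dimethylbenzoic acid | Cc1cccc(C)c1C(=O)O | starting material
2 | 2,6-dimethyl-3-nitrobenzoic acid | Cc1ccc([N+](=O)[O-])c(C)c1C(=O)O | intermediate
3 | 3-amino-2,6-dimethylbenzoic acid | Cc1ccc(N)c(C)c1C(=O)O | intermediate
4 | 3-carboxy-2,4-dimethylbenzenediazonium hydrogensulfate (not isolated) | Cc1ccc([N+]#N)c(C)c1C(=O)O.OS(=O)(=O)[O-] | intermediate
5 | 3-hydroxy-2,6-dimethylbenzoic acid | Cc1ccc(O)c(C)c1C(=O)O | intermediate
6 | 3-(hydroxymethyl)-2,4-dimethylphenol | Cc1ccc(O)c(C)c1CO | intermediate
7 | 3-(bromomethyl)-2,4-dimethylphenol | Cc1ccc(O)c(C)c1CBr | intermediate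
8 | 2,4-dimethyl-3-[(phenylsulfonyl)methyl]phenol (fragment 1) | Cc1ccc(O)c(C)c1CS(=O)(=O)c1ccccc1 | intermediate
9 | methyl (R)-citronellate | COC(=O)C[C@H](C)CCC=C(C)C | starting material
10 | methyl (3R)-5-(5,5-dimethyl-1,2,4-trioxolan-3-yl)-3-methylpentanoate (ozonide, not isolated) | COC(=O)C[C@H](C)CCC1OOC(C)(C)O1 | intermediate
11 | methyl (3R)-3-methyl-6-oxohexanoate | COC(=O)C[C@H](C)CCC=O | intermediate
12 | 2-bromoprop-2-en-1-ol | C=C(Br)CO | starting material
13 | [(2-bromoprop-2-en-1-yl)oxy](tert-butyl)dimethylsilane | C=C(Br)CO[Si](C)(C)C(C)(C)C | intermediate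
14 | methyl (3R,6RS)-8-[(tert-butyldimethylsilyl)oxy]-6-hydroxy-3-methyl-7-methylideneoctanoate | COC(=O)C[C@H](C)CCC(O)C(=C)CO[Si](C)(C)C(C)(C)C | intermediate
15 | methyl (3R)-8-[(tert-butyldimethylsilyl)oxy]-3-methyl-7-methylidene-6-oxooctanoate | COC(=O)C[C@H](C)CCC(=O)C(=C)CO[Si](C)(C)C(C)(C)C | intermediate
16 | methyl (3R,6S)-8-[(tert-butyldimethylsilyl)oxy]-6-hydroxy-3-methyl-7-methylideneoctanoate | COC(=O)C[C@H](C)CC[C@H](O)C(=C)CO[Si](C)(C)C(C)(C)C | intermediate
17 | methyl (3R,6S)-6,8-dihydroxy-3-methyl-7-methylideneoctanoate | COC(=O)C[C@H](C)CC[C@H](O)C(=C)CO | intermediate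
18 | methyl (3R,6S)-6,8-bis[(methoxycarbonyl)oxy]-3-methyl-7-methylideneoctanoate (fragment 2) | COC(=O)C[C@H](C)CC[C@H](OC(=O)OC)C(=C)COC(=O)OC | intermediate
19 | methyl (3R,6S)-9-(3-hydroxy-2,6-dimethylphenyl)-6-[(methoxycarbonyl)oxy]-3-methyl-7-methylidene-9-(phenylsulfonyl)nonanoate (both epimers at the sulfonyl carbon, not isolated) | COC(=O)C[C@H](C)CC[C@H](OC(=O)OC)C(=C)CC(S(=O)(=O)c1ccccc1)c1c(C)ccc(O)c1C | intermediate
20 | methyl (13R)-3-oxo-6-(phenylsulfonyl)-19-norlabda-1,4,8(17)-trien-15-oate (9α-H, 10β-methyl, both C6 epimers) | COC(=O)C[C@H](C)CC[C@H]1C(=C)CC(S(=O)(=O)c3ccccc3)C2=C(C)C(=O)C=C[C@]12C | intermediate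
21 | methyl (13R)-3-oxo-19-norlabda-1,4,8(17)-trien-15-oate | COC(=O)C[C@H](C)CC[C@H]1C(=C)CCC2=C(C)C(=O)C=C[C@]12C | intermediate
22 | methyl (13R)-3-oxo-19-norlabda-4,8(17)-dien-15-oate | COC(=O)C[C@H](C)CC[C@H]1C(=C)CCC2=C(C)C(=O)CC[C@]12C | intermediate
23 | (13R)-3-oxo-19-norlabda-4,8(17)-dien-15-oic acid | OC(=O)C[C@H](C)CC[C@H]1C(=C)CCC2=C(C)C(=O)CC[C@]12C | intermediate
24 | dilithium salt of the C3–C4 enolate and C15 carboxylate of (13R)-3-oxo-19-nor-5α-labd-8(17)-en-15-oic acid (not isolated) | [Li+].[Li+].[O-]C(=O)C[C@H](C)CC[C@H]1C(=C)CC[C@H]2C(C)=C([O-])CC[C@]12C | intermediate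
25 | (13R)-3-oxolabd-8(17)-en-15-oic acid | OC(=O)C[C@H](C)CC[C@H]1C(=C)CC[C@H]2C(C)(C)C(=O)CC[C@]12C | intermediate
26 | methyl (13R)-3-oxolabd-8(17)-en-15-oate | COC(=O)C[C@H](C)CC[C@H]1C(=C)CC[C@H]2C(C)(C)C(=O)CC[C@]12C | intermediate
27 | methyl (13R)-7α-hydroxy-3-oxolabd-8(17)-en-15-oate | COC(=O)C[C@H](C)CC[C@H]1C(=C)[C@H](O)C[C@H]2C(C)(C)C(=O)CC[C@]12C | intermediate
28 | 7α-chlorosulfite of 27 (not isolated) | COC(=O)C[C@H](C)CC[C@H]1C(=C)[C@H](OS(Cl)=O)C[C@H]2C(C)(C)C(=O)CC[C@]12C | intermediate
29 | methyl (13R)-17-chloro-3-oxolabd-7-en-15-oate | COC(=O)C[C@H](C)CC[C@H]1C(CCl)=CC[C@H]2C(C)(C)C(=O)CC[C@]12C | intermediate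
30 | methyl (13R)-17-acetoxy-3-oxolabd-7-en-15-oate | COC(=O)C[C@H](C)CC[C@H]1C(COC(C)=O)=CC[C@H]2C(C)(C)C(=O)CC[C@]12C | intermediate
31 | methyl (13R)-17-acetoxy-3β-hydroxylabd-7-en-15-oate | COC(=O)C[C@H](C)CC[C@H]1C(COC(C)=O)=CC[C@H]2C(C)(C)[C@@H](O)CC[C@]12C | target

## Step count and risks

Total step count: 23. Longest linear sequence: 16 steps (steps 7 and 9–13 from methyl (R)-citronellate, then steps 14–23).

**Step 14 (proposed new method).** Three processes may defeat it: ring closure through the ortho carbon C4 instead of the para carbon C10; loss of the C9 configuration by π–σ–π exchange or face selection at C10 against the ligand; and intermolecular second allylation leading to oligomers. The fallback uses known chemistry, sets out from 18 and rejoins the route at 22, so that ring A is built by annulation and the phenol 8 and steps 14–16 are not needed.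
- Dimethyl 3-oxopentanedioate is mono-methylated (K2CO3, MeI, acetone) to dimethyl 2-methyl-3-oxopentanedioate F1.
- F1 and 18 undergo the known palladium-catalysed double allylic alkylation of a 3-oxoglutarate by a 2-methylenepropane-1,3-diyl dicarbonate (Pd(PPh3)4, THF, 50 °C). The methylene carbon of F1 should take the primary allyl terminus and the methyl-bearing carbon should close the ring at C9 with net retention, giving dimethyl 1-methyl-6-[(3R)-5-methoxy-3-methyl-5-oxopentyl]-5-methylidene-2-oxocyclohexane-1,3-dicarboxylate F2.
- Krapcho demethoxycarbonylation (LiCl, wet DMSO, 140 °C) removes both β-keto ester groups to give methyl (3R)-3-methyl-5-(trans-2-methyl-6-methylidene-3-oxocyclohexyl)pentanoate F3.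
- Robinson annulation with ethyl vinyl ketone (NaOMe, MeOH, 0 °C then reflux) passes through the 1,5-diketone F4. The Michael addition occurs at the methyl-bearing α-carbon on the face away from the C9 side chain, which sets C10 by substrate control, and aldol condensation gives 22.

**Step 15.** Electron transfer into the cross-conjugated dienone may lead to reductive dimerization or reduction of the 1,2-alkene instead of C6–S cleavage. The fallback sets out from 20 and rejoins at 22 by reversing the order of the two reductions.
- [(Ph3P)CuH]6 (excess, wet benzene) first removes the 1,2-alkene to give methyl (13R)-3-oxo-6-(phenylsulfonyl)-19-norlabda-4,8(17)-dien-15-oate F5.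
- The C6–S bond of this simple γ-sulfonyl enone, which is much harder to over-reduce than the dienone, is then cleaved with SmI2 (THF/MeOH, −78 °C), and DBU brings the product into conjugation as 22.

**Step 21.** Chloride may return at C7 (unrearranged chloride), or HCl may be lost to give dienes. The fallback sets out from 27 and rejoins at 30 by transposing the alcohol instead of a halide.
- Ph3SiOReO3 (cat., Et2O, −50 to 0 °C) equilibrates the secondary allylic alcohol through a [3,3] shift of its perrhenate ester to the primary alcohol with the trisubstituted ring alkene, methyl (13R)-17-hydroxy-3-oxolabd-7-en-15-oate F6.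
- F6 is acetylated (Ac2O, pyridine, DMAP, 0 °C) to 30.

## Further compounds

F1 | step 14 | dimethyl 2-methyl-3-oxopentanedioate | COC(=O)CC(=O)C(C)C(=O)OC
F2 | step 14 | dimethyl 1-methyl-6-[(3R)-5-methoxy-3-methyl-5-oxopentyl]-5-methylidene-2-oxocyclohexane-1,3-dicarboxylate | COC(=O)C[C@H](C)CC[C@H]1C(=C)CC(C(=O)OC)C(=O)C1(C)C(=O)OC
F3 | step 14 | methyl (3R)-3-methyl-5-(trans-2-methyl-6-methylidene-3-oxocyclohexyl)pentanoate | COC(=O)C[C@H](C)CC[C@H]1C(=C)CCC(=O)[C@@H]1C
F4 | step 14 | methyl (3R)-3-methyl-5-[2-methyl-6-methylidene-3-oxo-2-(3-oxopentyl)cyclohexyl]pentanoate | COC(=O)C[C@H](C)CC[C@H]1C(=C)CCC(=O)[C@]1(C)CCC(=O)CC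
F5 | step 15 | methyl (13R)-3-oxo-6-(phenylsulfonyl)-19-norlabda-4,8(17)-dien-15-oate | COC(=O)C[C@H](C)CC[C@H]1C(=C)CC(S(=O)(=O)c3ccccc3)C2=C(C)C(=O)CC[C@]12C
F6 | step 21 | methyl (13R)-17-hydroxy-3-oxolabd-7-en-15-oate | COC(=O)C[C@H](C)CC[C@H]1C(CO)=CC[C@H]2C(C)(C)C(=O)CC[C@]12C
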